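The numbers of this flask are those of an exercise, and the outcome is calculated.

The free base holds acid set free far harder than the nucleophile does, so the charge of free base tells you when the nucleophile starts paying for the acid.

    nucleophile + acid set free ⇌ protonated nucleophile, settled at all times (K1 = 640 L mol⁻¹)
    nucleophile + acid set free ⇌ idle adduct, settled at all times (K2 = 8.1 L mol⁻¹)
    electrophile + nucleophile → acid set free + target (k3 = 0.56 L mol⁻¹ s⁻¹)
    acid set free + scavenger → scavenged by-product (k4 = 23 L mol⁻¹ s⁻¹)
    acid set free + free base ⇌ salt of the base, settled at all times (K5 = 3.3 × 10⁶ L mol⁻¹)
    acid set free + target → side product (k6 = 0.51 L mol⁻¹ s⁻¹)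

electrophile 10 mM; nucleophile 30.0 mM; free base 3.00 mM; scavenger 5.00 mM; time 4.0 min

- for acid set free the idle adduct is counted in
- run time (flask): 4.0 min

* part of the electrophile that has reacted at 4.0 min
* share of free nucleophile in free nucleophile and protonated nucleophile together, at 4.0 min

Take c first. With the nucleophile in excess, the electrophile falls pseudo-first-order: what remains is e^(−n), where n = k·B̄·t. Here k is the rate constant of the electrophile step, B̄ the mean free nucleophile over the run, and t the time.

B̄ depends on c, so go round. Each turnover uses one nucleophile and sets free one acid. The free base takes the first 3.00 mM of acid. Later acid lands on the nucleophile as protonated nucleophile rather than as idle adduct. Leaving the scavenger out, I reckon the loss of free nucleophile by the end as L = 2·E·c − F, with E the electrophile charge and F the base charge. For B̄, take the nucleophile charge less 0.5·L.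

| Round | B̄ | n | c |
|---|---|---|---|
| first | 30.0 mM | 4.03 | 98.2 % |
| second | 21.7 mM | 2.91 | 94.6 % |
| third | 22.0 mM | 2.96 | 94.8 % |

The first row spends no nucleophile, so its c is too high. The second row puts that c back, and the count falls to 2.91. The third row moves c by 0.20 percentage points, so I stop there.

Carry the lifetime count, k times mean free nucleophile times time. My answer is c near 94.8 %. The scavenger is not in this reckoning, so it stops short of fr, and I commit to no number there.

The forecast says 93.5 % and 87 %, holding that “the nucleophile stays in excess at about 18 mM free”. Its c stands 1.3 points below mine.

The flask gives 93.8 % for c and 87.0 % for fr. At 4.00 min the flask holds free nucleophile at 59.7 % of its charge, with 3.25 mM of scavenged by-product. Read back, that c is a count of 2.77, lower than my 2.96. Now take the neighbour flask with 4.0 mM of electrophile. Putting 94.8 % into L gives a count of 3.72, so 2.42 % should remain. That neighbour flask holds 2.74 % of its electrophile at 4.00 min.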